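**Retrosynthetic overview**
- The target comes from its 11,12-didehydro acid by chemoselective diimide reduction of the disubstituted side-chain olefin.
- Key step: Ireland–Claisen [3,3] rearrangement of a C11 allylic acetate forms the C13–C14 bond, relays chirality from C11 to C13 and gives the free acid directly.
- The allylic acetate comes from an ent-drimane-type C11 aldehyde by alkenylation with (E)-1-bromopropene (C11 set under control of C9), then acetylation, axial-selective C3 reduction and exo-to-endo olefin transposition.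
- The aldehyde comes from andrographolide by dehydration to the 11,13-diene, 19-O-acetylation, C3 oxidation and cleavage of C11=C12.
- Ring order: no ring is built. Both carbocycles with C4, C5, C9 and C10 are bought in andrographolide; C3 is inverted by oxidation/reduction.

Assumption: ent-labdane numbering (C1–C20) is used throughout, and andrographolide, (E)-1-bromoprop-1-ene and all reagents are taken as commercial.

**Route**

Step 1
Reactants: 1 andrographolide
Product: 2 14-deoxy-11,12-didehydroandrographolide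
Conditions: neutral Al2O3, pyridine, reflux
Reagents that add atoms: none
Why: Vinylogous E1cB dehydration (C11-H removed, C14-OH expelled) gives the conjugated (11E)-diene butenolide without touching any ring stereocentre.

Step 2
Reactants: 2 14-deoxy-11,12-didehydroandrographolide
Product: 3 19-O-acetyl-14-deoxy-11,12-didehydroandrographolide
Conditions: AcCl (1.1 equiv), 2,4,6-collidine, CH2Cl2, −78 °C
Reagents that add atoms: acetyl chloride CC(=O)Cl
Why: Chemoselective O-acylation, because the primary C19-OH reacts far faster than the secondary C3-OH flanked by quaternary C4.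

Step 3
Reactants: 3 19-O-acetyl-14-deoxy-11,12-didehydroandrographolide
Product: 4 19-O-acetyl-3-oxo-14-deoxy-11,12-didehydroandrographolide
Conditions: Dess–Martin periodinane, CH2Cl2, 0 °C → rt
Reagents that add atoms: none
Why: Dess–Martin oxidation of the only free alcohol; the β-acetoxy ketone can neither eliminate (C4 is quaternary) nor retro-aldolise (O19 is acylated).

Step 4
Reactants: 4 19-O-acetyl-3-oxo-14-deoxy-11,12-didehydroandrographolide
Product: 6 19-acetoxy-3-oxo-12,13,14,15,16-pentanor-ent-labd-8(17)-en-11-al, via vicinal diol 5 (not isolated)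
Conditions: OsO4 (2 mol%), NMO (1.05 equiv), acetone/H2O, 0 °C; then NaIO4, pH 7, rt
Reagents that add atoms: osmium tetroxide O=[Os](=O)(=O)=O (catalytic, delivers the C11 oxygen); N-methylmorpholine N-oxide C[N+]1([O-])CCOCC1 (re-oxidant that supplies that oxygen)
Why: Upjohn dihydroxylation then periodate glycol cleavage; with NMO limiting, OsO4 should take the unhindered trans-C11=C12 of the diene ahead of the shielded ring methylene and the electron-poor C13=C14, and the equatorial C9-CHO is the stable epimer.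

Step 5
Reactants: 6 19-acetoxy-3-oxo-12,13,14,15,16-pentanor-ent-labd-8(17)-en-11-al; 7 (E)-1-bromoprop-1-ene
Product: 9 (11R,12E)-19-acetoxy-11-hydroxy-14,15-dinor-ent-labda-8(17),12-dien-3-one, via (E)-prop-1-enylchromium(III) dichloride 8 (not isolated)
Conditions: CrCl2 (4 equiv), NiCl2 (2 mol%), DMF, rt
Reagents that add atoms: none
Why: Nozaki–Hiyama–Kishi alkenylation is aldehyde-selective (C3 ketone and acetate untouched) and keeps the E geometry; Felkin–Anh addition anti to quaternary C10, passing H-9, is predicted to set 11R.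

Step 6
Reactants: 9 (11R,12E)-19-acetoxy-11-hydroxy-14,15-dinor-ent-labda-8(17),12-dien-3-one
Product: 10 (11R,12E)-11,19-diacetoxy-14,15-dinor-ent-labda-8(17),12-dien-3-one
Conditions: Ac2O, DMAP (cat.), pyridine, CH2Cl2, rt
Reagents that add atoms: acetic anhydride CC(=O)OC(C)=O
Why: DMAP-catalysed O-acetylation of the only hydroxyl installs the acetate whose two carbons become C14 and C15.

Step 7
Reactants: 10 (11R,12E)-11,19-diacetoxy-14,15-dinor-ent-labda-8(17),12-dien-3-one
Product: 11 (3S,11R,12E)-11,19-diacetoxy-14,15-dinor-ent-labda-8(17),12-dien-3-ol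
Conditions: L-Selectride (1.2 equiv), THF, −78 °C; then H2O
Reagents that add atoms: none
Why: Bulky-hydride ketone reduction; equatorial attack on the 4,4-disubstituted cyclohexanone (avoiding the axial H-1 and H-5) gives the axial 3-OH (3S), anti to C19, while the acetates survive at −78 °C.

Step 8
Reactants: 11 (3S,11R,12E)-11,19-diacetoxy-14,15-dinor-ent-labda-8(17),12-dien-3-ol
Product: 12 (3S,11R,12E)-11,19-diacetoxy-14,15-dinor-ent-labda-7,12-dien-3-ol
Conditions: achiral Co(III)Cl complex of N,N′-bis(3,5-di-tert-butylsalicylidene)ethylenediamine (3 mol%), PhSiH3 (3 mol%), benzene, rt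
Reagents that add atoms: none
Why: Cobalt-hydride hydrogen-atom-transfer olefin transposition by one position; H adds to the 1,1-disubstituted methylene and is taken back from the accessible C7-H2 and not the hindered C9-H, and the 1,2-disubstituted C12=C13 is inert.

Step 9
Reactants: 12 (3S,11R,12E)-11,19-diacetoxy-14,15-dinor-ent-labda-7,12-dien-3-ol
Product: 15 (3S,11E,13S)-19-acetoxy-3-hydroxy-ent-labda-7,11-dien-15-oic acid, via tris-silylated bis(ketene acetal) 13 (not isolated), via rearranged trimethylsilyl ester 14 (not isolated)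
Conditions: LDA (4 equiv), TMSCl–Et3N (in situ), THF, −78 °C → 50 °C; then 1 M HCl
Reagents that add atoms: none
Why: Ireland–Claisen [3,3]-sigmatropic rearrangement through a chair with the decalin substituent on C11 equatorial transfers chirality suprafacially from C11 (R) to C13 and forms C13–C14 and the 11E olefin; the C19 ketene acetal and 3-O-TMS ether revert on acidic work-up.

Step 10
Reactants: 15 (3S,11E,13S)-19-acetoxy-3-hydroxy-ent-labda-7,11-dien-15-oic acid
Product: 16 (3R)-5-[(1R,4aS,5R,6S,8aS)-5-(acetoxymethyl)-6-hydroxy-2,5,8a-trimethyl-1,4,4a,5,6,7,8,8a-octahydronaphthalen-1-yl]-3-methylpentanoic acid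
Conditions: 2-nitrobenzenesulfonyl hydrazide, Et3N, CH2Cl2, rt
Reagents that add atoms: none
Why: Diimide reduction (concerted syn H2 transfer) takes the 1,2-disubstituted C11=C12 and leaves the hindered trisubstituted C7=C8 and all stereocentres alone; C13 becomes 13R by CIP priority change only.

**Compound list**

Ring stereocentres C4, C5, C9 and C10 are as in andrographolide in every compound. C10-CH3, C4-CH2O and the C9 substituent lie on one face; H-5, H-9 and, from 11 on, the axial 3-OH lie on the other.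

1 | andrographolide | OC[C@@]1(C)[C@H]2CCC(=C)[C@@H](C/C=C3\[C@H](O)COC3=O)[C@]2(C)CC[C@H]1O | starting material
2 | 14-deoxy-11,12-didehydroandrographolide | OC[C@@]1(C)[C@H]2CCC(=C)[C@@H](/C=C/C3=CCOC3=O)[C@]2(C)CC[C@H]1O | intermediate
3 | 19-O-acetyl-14-deoxy-11,12-didehydroandrographolide | CC(=O)OC[C@@]1(C)[C@H]2CCC(=C)[C@@H](/C=C/C3=CCOC3=O)[C@]2(C)CC[C@H]1O | intermediate
4 | 19-O-acetyl-3-oxo-14-deoxy-11,12-didehydroandrographolide | CC(=O)OC[C@@]1(C)[C@H]2CCC(=C)[C@@H](/C=C/C3=CCOC3=O)[C@]2(C)CCC1=O | intermediate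
5 | 11,12-syn-diol of 4 (two diastereomers, not isolated) | CC(=O)OC[C@@]1(C)[C@H]2CCC(=C)[C@@H](C(O)C(O)C3=CCOC3=O)[C@]2(C)CCC1=O | intermediate
6 | 19-acetoxy-3-oxo-12,13,14,15,16-pentanor-ent-labd-8(17)-en-11-al | CC(=O)OC[C@@]1(C)[C@H]2CCC(=C)[C@@H](C=O)[C@]2(C)CCC1=O | intermediate
7 | (E)-1-bromoprop-1-ene | C/C=C/Br | starting material
8 | (E)-prop-1-enylchromium(III) dichloride (not isolated) | C/C=C/[Cr](Cl)Cl | intermediate
9 | (11R,12E)-19-acetoxy-11-hydroxy-14,15-dinor-ent-labda-8(17),12-dien-3-one | CC(=O)OC[C@@]1(C)[C@H]2CCC(=C)[C@@H]([C@H](O)/C=C/C)[C@]2(C)CCC1=O | intermediate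
10 | (11R,12E)-11,19-diacetoxy-14,15-dinor-ent-labda-8(17),12-dien-3-one | CC(=O)OC[C@@]1(C)[C@H]2CCC(=C)[C@@H]([C@H](OC(C)=O)/C=C/C)[C@]2(C)CCC1=O | intermediate
11 | (3S,11R,12E)-11,19-diacetoxy-14,15-dinor-ent-labda-8(17),12-dien-3-ol | CC(=O)OC[C@@]1(C)[C@H]2CCC(=C)[C@@H]([C@H](OC(C)=O)/C=C/C)[C@]2(C)CC[C@@H]1O | intermediate
12 | (3S,11R,12E)-11,19-diacetoxy-14,15-dinor-ent-labda-7,12-dien-3-ol | CC(=O)OC[C@@]1(C)[C@H]2CC=C(C)[C@@H]([C@H](OC(C)=O)/C=C/C)[C@]2(C)CC[C@@H]1O | intermediate
13 | (3S,11R,12E)-3-(trimethylsilyloxy)-11,19-bis[1-(trimethylsilyloxy)vinyloxy]-14,15-dinor-ent-labda-7,12-diene (not isolated) | C=C(O[Si](C)(C)C)OC[C@@]1(C)[C@H]2CC=C(C)[C@@H]([C@H](OC(=C)O[Si](C)(C)C)/C=C/C)[C@]2(C)CC[C@@H]1O[Si](C)(C)C | intermediate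
14 | trimethylsilyl (3S,11E,13S)-3-(trimethylsilyloxy)-19-[1-(trimethylsilyloxy)vinyloxy]-ent-labda-7,11-dien-15-oate (not isolated) | C=C(O[Si](C)(C)C)OC[C@@]1(C)[C@H]2CC=C(C)[C@@H](/C=C/[C@@H](C)CC(=O)O[Si](C)(C)C)[C@]2(C)CC[C@@H]1O[Si](C)(C)C | intermediate
15 | (3S,11E,13S)-19-acetoxy-3-hydroxy-ent-labda-7,11-dien-15-oic acid | CC(=O)OC[C@@]1(C)[C@H]2CC=C(C)[C@@H](/C=C/[C@@H](C)CC(=O)O)[C@]2(C)CC[C@@H]1O | intermediate
16 | (3S,13R)-19-acetoxy-3-hydroxy-ent-labd-7-en-15-oic acid, i.e. (3R)-5-[(1R,4aS,5R,6S,8aS)-5-(acetoxymethyl)-6-hydroxy-2,5,8a-trimethyl-1,4,4a,5,6,7,8,8a-octahydronaphthalen-1-yl]-3-methylpentanoic acid | CC(=O)OC[C@@]1(C)[C@H]2CC=C(C)[C@@H](CC[C@@H](C)CC(=O)O)[C@]2(C)CC[C@@H]1O | target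

**Totals**
Total step count: 10. Longest linear sequence: 10 steps (fully linear from andrographolide).

**Three steps most likely to fail**

Step 4 (chemoselectivity of the cleavage). The ring methylene is an electron-rich olefin and may be dihydroxylated alongside or ahead of C11=C12. The fallback sets out from 4 and masks that olefin. mCPBA (1.05 equiv, NaHCO3, CH2Cl2, 0 °C) epoxidises the isolated 8(17)-olefin from the face anti to the C10 methyl and leaves the electron-poor diene, giving the spiro-epoxide F1. Ozonolysis (O3, CH2Cl2/MeOH, −78 °C; Me2S) then needs no selectivity, since over-oxidation only degrades the departing butenolide fragment, and gives the epoxy-aldehyde F2. Stereospecific deoxygenation (Ph3P=Se, TFA, CH2Cl2, 0 °C) restores the methylene, and the route is rejoined at 6.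

Step 5 (facial selectivity at C11). The Felkin preference between the quaternary C10 and the sp2 C8 flank is a prediction, and an 11S-rich product would lead to the wrong C13 epimer. The fallback keeps the sigmatropic relay but pairs 11S with a Z-olefin, which converges on the same C13 configuration. It sets out from 6: NHK coupling with (Z)-1-bromoprop-1-ene (C/C=C\Br), through (Z)-prop-1-enylchromium(III) dichloride F3, gives the (11S,12Z)-allylic alcohol F4. Acetylation gives the diacetate F5, L-Selectride the 3S-alcohol F6, and cobalt-hydride transposition the Δ7-isomer F7. LDA/TMSCl then gives the silyl ketene acetal F8, whose chair [3,3] shift (C9 substituent equatorial, Z-methyl axial) gives the same silyl ester. The route is rejoined at 14, and hence 15.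

Step 8 (Δ7 versus Δ8(9) and integrity of C9). Radical transposition could abstract the C9-H and give the tetrasubstituted olefin. The fallback sets out from 11 and uses a pericyclic relay in place of a radical one. In liquid SO2/CH2Cl2 (−20 °C → rt, sealed tube) an ene reaction at the methylene, with transfer of a C7-H, gives the allylic sulfinic acid F9. A 1,3-sulfinyl shift gives the C7-sulfinic acid F10, and retro-ene loss of SO2 places the hydrogen on C17. The route is rejoined at 12.

**Further compounds**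
F1 | step 4 | 8,17-epoxide of 4 (oxygen anti to the C10 methyl) | CC(=O)OC[C@@]1(C)[C@H]2CC[C@@]3(CO3)[C@@H](/C=C/C4=CCOC4=O)[C@]2(C)CCC1=O
F2 | step 4 | 19-acetoxy-8,17-epoxy-3-oxo-12,13,14,15,16-pentanor-ent-labdan-11-al | CC(=O)OC[C@@]1(C)[C@H]2CC[C@@]3(CO3)[C@@H](C=O)[C@]2(C)CCC1=O
F3 | step 5 | (Z)-prop-1-enylchromium(III) dichloride | C/C=C\[Cr](Cl)Cl
F4 | step 5 | (11S,12Z)-19-acetoxy-11-hydroxy-14,15-dinor-ent-labda-8(17),12-dien-3-one | CC(=O)OC[C@@]1(C)[C@H]2CCC(=C)[C@@H]([C@@H](O)/C=C\C)[C@]2(C)CCC1=O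
F5 | step 5 | (11S,12Z)-11,19-diacetoxy-14,15-dinor-ent-labda-8(17),12-dien-3-one | CC(=O)OC[C@@]1(C)[C@H]2CCC(=C)[C@@H]([C@@H](OC(C)=O)/C=C\C)[C@]2(C)CCC1=O
F6 | step 5 | (3S,11S,12Z)-11,19-diacetoxy-14,15-dinor-ent-labda-8(17),12-dien-3-ol | CC(=O)OC[C@@]1(C)[C@H]2CCC(=C)[C@@H]([C@@H](OC(C)=O)/C=C\C)[C@]2(C)CC[C@@H]1O
F7 | step 5 | (3S,11S,12Z)-11,19-diacetoxy-14,15-dinor-ent-labda-7,12-dien-3-ol | CC(=O)OC[C@@]1(C)[C@H]2CC=C(C)[C@@H]([C@@H](OC(C)=O)/C=C\C)[C@]2(C)CC[C@@H]1O
F8 | step 5 | (3S,11S,12Z)-3-(trimethylsilyloxy)-11,19-bis[1-(trimethylsilyloxy)vinyloxy]-14,15-dinor-ent-labda-7,12-diene | C=C(O[Si](C)(C)C)OC[C@@]1(C)[C@H]2CC=C(C)[C@@H]([C@@H](OC(=C)O[Si](C)(C)C)/C=C\C)[C@]2(C)CC[C@@H]1O[Si](C)(C)C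
F9 | step 8 | (3S,11R,12E)-11,19-diacetoxy-3-hydroxy-14,15-dinor-ent-labda-7,12-diene-17-sulfinic acid | CC(=O)OC[C@@]1(C)[C@H]2CC=C(CS(=O)O)[C@@H]([C@H](OC(C)=O)/C=C/C)[C@]2(C)CC[C@@H]1O
F10 | step 8 | (3S,11R,12E)-11,19-diacetoxy-3-hydroxy-14,15-dinor-ent-labda-8(17),12-diene-7-sulfinic acid (C7 epimers) | CC(=O)OC[C@@]1(C)[C@H]2CC(S(=O)O)C(=C)[C@@H]([C@H](OC(C)=O)/C=C/C)[C@]2(C)CC[C@@H]1O
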